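## The problem

Compound 16 is an acyclic diarylheptanoid: a C1–C7 chain with a 4-hydroxy-3-methoxyphenyl ring at each end, oxygen on C3 and C5, and an acetyl group on one of these two oxygens; no ring has to be made. The work is to assemble the seven-carbon chain and to set two stereocentres, C3 and C5, both S, in an anti 1,3-relationship. Because the two aryl ends are identical, the parent (3S,5S)-diol has a twofold axis through C4, so its hydroxyls are equivalent and acetylation of either gives 16, whereas the syn diol would be meso. C3 and C5 are close enough for one to direct the other (through a β-hydroxy ketone or an epoxy alcohol), but they can also be set independently, and a stereochemical slip at either centre then surfaces as the separable meso diastereomer. The delicate groups are the two free phenols, which are acidic, easily oxidised and incompatible with organolithium reagents unless masked, and the secondary acetate beside a free hydroxyl, which will not survive strong base, hydride or hot aqueous acid. The feature that opens the chosen route is the single methylene C4 between the two carbinol carbons: with C3 and C5 made as carbon–boron centres, C3–C4 is the two-carbon unit of a terminal alkene that can be diborated, and C4 is then the carbon on a primary boron that can migrate to a carbenoid carbon destined to be C5.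

## Retrosynthesis

**16 from 15 (the two aryl O–Si bonds).** The last step should be the gentlest, because 16 carries an acetate beside a free hydroxyl. The phenols are therefore carried as triisopropylsilyl ethers from the first step. These tolerate sec-butyllithium at −78 °C, boranes, ylides, perborate and mild acid, and buffered fluoride cleaves an aryl silyl ether far faster than it disturbs an acetate. Benzyl ethers were the neighbouring choice and would leave under neutral hydrogenolysis, but their O–CH2 hydrogens are a liability toward the alkyllithium base used earlier. Precursor 15 differs from 16 only by the two silyl groups.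

**15 from 13 by way of 14 (the acetate C–O bond).** In diol 13 the two hydroxyls are exchanged by the twofold axis, so no site selectivity is needed, only a stop after one acylation. The cyclic orthoester 14 bridges O3 and O5 with a single acetate carbon, and its hydrolysis can release one acetyl group and no more; either mode of ring opening gives 15. Direct acylation with one equivalent of an anhydride would give a statistical mixture and is set aside.

**13 from 12 (both carbinol C–O bonds).** Each hydroxyl is traced to a pinacol boronic ester on the same carbon. Oxidation of C–B goes with retention, so the (3S,5S) arrangement of 12 is that of 13. This moves the stereochemical problem from C–O to C–B bonds, where carbon–carbon bond formation under reagent control is available. 12 is no smaller than 13, but it is the direct product of the key step.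

**12 from 9 and 10 (C4–C5, the key cut).** With C5 as a carbenoid carbon and C4 as a carbon on boron, 12 divides into the 1,2-bis(boronic ester) 9 and the α-lithiated benzoate 10.
- Against aldol-type cuts through a carbonyl group, this cut needs no later change of oxidation state and does not rely on C3 to induce C5. 10 adds to boron with retention and the C4–B bond then migrates with inversion, so the configuration of 10 alone decides C5.
- The cut is nearly central: 9 holds one arene, four chain carbons and one stereocentre, 10 the other arene and three chain carbons.
- The forward reaction must choose the primary boron of 9 over the secondary one. 10 is not isolable; it is made in the flask from ester 5 with sec-butyllithium and (+)-sparteine, and the diamine-bound carbenoid is bulky enough to feel the difference between a CH2–B and a CH–B centre sharply.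
- The 2,4,6-triisopropylbenzoate is preferred to a dialkylcarbamate on oxygen because its boronate complex 11 rearranges on gentle warming. No Lewis acid is needed in a molecule that holds a second boronic ester.

**9 from 7 and 8 (the C3–B and C4–B bonds).** Both boron atoms are removed together, which leaves the terminal alkene 7 and commercial diboron 8. The forward reaction is a catalytic enantioselective diboration, which must add the two boron atoms to one face of an alkene that carries only a primary alkyl substituent. The neighbouring cut, a first insertion of 10 into a one-carbon diboron unit, would take C3 from the same reagent as C5. It would, however, require the short-lived carbenoid in two separate operations and an α-boryl methylene to survive it, and is held in reserve. With catalyst control at C3 and reagent control at C5 the two centres are set independently. The minor enantiomer of 9 and the minor enantiomer of 10 are each channelled into the meso series, and only the coincidence of both errors gives the enantiomer of 12.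

**7 from 4 by way of 6 (C3=C4).** The alkene is cut at its double bond into aldehyde 6 and a one-carbon ylide, and 6 is the oxidation product of alcohol 4. This lets one alcohol serve both halves of the molecule: three of its carbons become C1–C3 by way of 7 and 9, and three become C5–C7 by way of 5 and 10. Both operations are routine and tolerate the aryl silyl ether.

**5, 4, 2 and 1.** 5 is the Mitsunobu ester of alcohol 4, which comes from silyl ether 2 by hydroboration to 3 and oxidation. 2 is the silyl ether of eugenol 1, which already holds the guaiacyl ring and the three-carbon side chain. Starting from the allylphenol avoids silylating a phenol selectively beside a primary alcohol.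

## Roads not taken

Alternative 1: The cut is at C2–C3 and C5–C6, so that C3–C5 come from propane-1,3-diol A1 and each flank from allyl acetate A2.
- Forward step: A1 and two molecules of A2 would couple under a chiral cyclometallated iridium catalyst (from [Ir(cod)Cl]2, a chiral bisphosphine, a nitrobenzoic acid and Cs2CO3). The diol is dehydrogenated one end at a time and each aldehyde is allylated, giving (4S,6S)-nona-1,8-diene-4,6-diol A3 with both carbinol centres set in one flask.
- Merits: the chirality is catalytic and the starting materials are trivial. Because both ends are allylated under catalyst control, wrong-handed events are drained into the meso isomer, so A3 should be of very high optical purity. In these respects this road is better than the chosen one, which needs a stoichiometric chiral diamine, cryogenic organolithium chemistry and a platinum catalyst with a chiral ligand of its own.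
- Weak point for this target: each allyl group supplies three carbons where the target has two between carbinol and arene. The internal alkene carbon of A3 maps onto C1 or C7 and the terminal CH2 onto nothing. Direct arylation of the vinyl groups (cross-metathesis with a styrene, Heck reaction) would give a three-carbon tether. After protection of the diol, both alkenes would have to be cleaved oxidatively, the arenes added as aryl-metal reagents and the two new benzylic hydroxyls removed by reduction, roughly six operations that only repair the carbon count.
- Comparison: against the catalytic economy of A3 the chosen plan sets the fact that in 12 every carbon and both arenes are already in their final places when the second stereocentre is made, so that only oxidation, acetylation and desilylation remain.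

Alternative 2: The cut is at C3–O together with the C4–H bond that a hydride would make. The diol is traced to an erythro trans-3,4-epoxy-5-ol A5 and this to the (5S)-configured E-allylic alcohol A4 (target numbering), both with the phenols as benzyl ethers.
- Forward step: A4 would be epoxidised with Ti(OiPr)4, the matched dialkyl tartrate and an alkyl hydroperoxide (Sharpless asymmetric epoxidation of a secondary allylic alcohol). Reagent and C5 centre reinforce each other and A5 forms on the erythro face. Hydroxyl-directed hydride delivery from NaAlH2(OCH2CH2OMe)2 to C4 would then give the anti 1,3-diol.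
- Merits: cheap, scalable reagents, no cryogenic organolithium chemistry, no precious-metal catalyst and a well-understood stereochemical outcome. The benzyl ethers can leave by hydrogenolysis without touching the acetate. On cost and scale this road is at least the equal of the chosen one.
- Weak points: A4 must itself be enantiopure, which needs a further asymmetric operation or a kinetic resolution that discards half the material. The E-allylic alcohol needs a C–C bond-forming sequence of its own. The regiochemistry of the reductive opening is less secure for a secondary epoxy alcohol flanked by methylene groups on both sides than for primary 2,3-epoxy alcohols, so some attack at C3 must be expected.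
- Comparison: the chosen plan has no regiochemical question at the oxygenation stage, because each oxygen enters exactly where a boron atom sits. It also sets the two centres by two independent controllers rather than one centre from the other, and it should be no longer.

Alternative 3: The cut is at C5–O of the acetate, which would be made by moving an acetate from benzylic C7 to C5 across a C5=C6 alkene. The substrate is the (3S,5E,7R)-7-acetoxy-3-silyloxyhept-5-ene A6, with one phenol as benzyl ether and the one next to C7 as tert-butyl carbonate.
- Forward step: with PdCl2(MeCN)2 (divalent palladium) the alkene is activated, the acetate carbonyl adds to C5 through a six-membered acetoxonium intermediate, and the C7–O bond breaks. This gives the (3S,5R,6E)-5-acetate A7 with an E styrene, the chirality of C7 being passed suprafacially to C5.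
- Merits: the acetate is placed on one defined oxygen by the bond-forming event itself, with O3 differently protected, so no monoacetylation step is needed. For an analogue with two different arenes, where the hydroxyls are not equivalent, this road would be clearly superior to the chosen one.
- Weak points for this target: that advantage is not needed, since diol 13 is C2-symmetric. A6 already contains two stereocentres in a remote 1,5-relationship that cannot control one another. A benzylic acetate para to an oxygen substituent ionises easily even with the carbonate damping the ring, which opens paths to racemisation and diene formation. The shift is an equilibrium held on the product side only by styrene conjugation. The hydrogenation that follows must saturate the styrene of A7 without hydrogenolysis of the allylic acetate. Three different protecting groups are carried.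
- Comparison: the chosen plan should be shorter and has no step in which the C5 configuration depends on a labile benzylic centre. Against the built-in regiocontrol of this road it sets one extra but undemanding orthoester step.

Key step: step 7

Remark on the chemistry: (+)-sparteine is taken to be purchasable; with sec-butyllithium it removes the pro-R α-hydrogen of an alkyl 2,4,6-triisopropylbenzoate (the mirror image of what the (−)-enantiomer does), and boron and tin electrophiles are taken to replace lithium with retention. Both enantiomers of the TADDOL-derived phenylphosphonite are taken to be available from the two tartaric acids; the one that leads to (R)-9 is used.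

## Route

Step 1
Reactants: 1 eugenol (4-allyl-2-methoxyphenol)
Product: 2 (4-allyl-2-methoxyphenoxy)triisopropylsilane
Conditions: TIPSCl, imidazole, DMF, rt
Reagents that add atoms: triisopropylsilyl chloride, CC(C)[Si](Cl)(C(C)C)C(C)C
Why: Silylation of a phenol with a silyl chloride and imidazole; the hindered aryl silyl ether withstands the borane, ylide, alkyllithium and mild acid steps that follow and leaves with fluoride at the end.

Step 2
Reactants: 2 (4-allyl-2-methoxyphenoxy)triisopropylsilane
Product: 4 3-[3-methoxy-4-(triisopropylsilyloxy)phenyl]propan-1-ol, via 9-BBN adduct 3 (not isolated)
Conditions: 9-BBN, THF, 0 °C → rt; then NaBO3·4H2O, THF/H2O, rt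
Reagents that add atoms: sodium perborate tetrahydrate (NaBO3·4H2O), [Na+].[O-]OB=O
Why: Hydroboration–oxidation; 9-BBN adds to the terminal alkene with anti-Markovnikov selectivity and the C–B bond is oxidised with retention. Perborate is used instead of alkaline peroxide to spare the aryl silyl ether.

Step 3
Reactants: 4 3-[3-methoxy-4-(triisopropylsilyloxy)phenyl]propan-1-ol
Product: 5 3-[3-methoxy-4-(triisopropylsilyloxy)phenyl]propyl 2,4,6-triisopropylbenzoate
Conditions: 2,4,6-triisopropylbenzoic acid, PPh3, DIAD, THF, 0 °C → rt
Reagents that add atoms: 2,4,6-triisopropylbenzoic acid, CC(C)c1cc(C(C)C)c(C(O)=O)c(C(C)C)c1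
Why: Mitsunobu esterification of a primary alcohol. The hindered benzoate resists carbonyl attack by sec-butyllithium, directs α-deprotonation and later acts as the leaving group of the 1,2-migration.

Step 4
Reactants: 4 3-[3-methoxy-4-(triisopropylsilyloxy)phenyl]propan-1-ol
Product: 6 3-[3-methoxy-4-(triisopropylsilyloxy)phenyl]propanal
Conditions: Dess–Martin periodinane, CH2Cl2, rt
Reagents that add atoms: none
Why: Oxidation of a primary alcohol to the aldehyde with a hypervalent iodine reagent under nearly neutral conditions; it stops at the aldehyde and leaves the aryl silyl ether and the electron-rich ring alone.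

Step 5
Reactants: 6 3-[3-methoxy-4-(triisopropylsilyloxy)phenyl]propanal
Product: 7 4-[3-methoxy-4-(triisopropylsilyloxy)phenyl]but-1-ene
Conditions: Ph3PCH3Br, KN(SiMe3)2, THF, 0 °C; then 6, 0 °C → rt
Reagents that add atoms: methyltriphenylphosphonium bromide, C[P+](c1ccccc1)(c1ccccc1)c1ccccc1.[Br-]
Why: Wittig methylenation; the unstabilised ylide turns the aldehyde into the terminal alkene and supplies the carbon that becomes C4. A slight deficit of base relative to the phosphonium salt leaves no free amide to enolise the aldehyde or attack the silyl ether.

Step 6
Reactants: 7 4-[3-methoxy-4-(triisopropylsilyloxy)phenyl]but-1-ene; 8 bis(pinacolato)diboron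
Product: 9 (R)-4-[3-methoxy-4-(triisopropylsilyloxy)phenyl]-1,2-bis(pinacolboryl)butane
Conditions: Pt(dba)3 (cat.), TADDOL-derived phenylphosphonite (cat., the enantiomer leading to (R)-9), THF, 60 °C
Reagents that add atoms: none
Why: Platinum-catalysed enantioselective 1,2-diboration of a monosubstituted alkene: the B–B bond adds oxidatively to zerovalent platinum, the alkene inserts into a Pt–B bond on the face chosen by the chiral phosphonite, and reductive elimination delivers both boron atoms syn, which fixes C3 as R. The aryl silyl ether and the methoxyarene are inert to the catalyst.

Step 7
Reactants: 5 3-[3-methoxy-4-(triisopropylsilyloxy)phenyl]propyl 2,4,6-triisopropylbenzoate; 9 (R)-4-[3-methoxy-4-(triisopropylsilyloxy)phenyl]-1,2-bis(pinacolboryl)butane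
Product: 12 (3S,5S)-1,7-bis[3-methoxy-4-(triisopropylsilyloxy)phenyl]-3,5-bis(pinacolboryl)heptane, via lithiated benzoate 10 (not isolated), via boronate complex 11 (not isolated)
Conditions: 5 (slight excess), s-BuLi, (+)-sparteine, Et2O, −78 °C; then 9 in Et2O, −78 °C; then −78 °C → 35 °C
Reagents that add atoms: none
Why: sec-Butyllithium and (+)-sparteine remove the pro-R α-hydrogen of 5 and give the configurationally stable (R)-carbenoid 10 (sparteine-mediated asymmetric deprotonation). The primary boron of 9 takes the place of lithium with retention to give the tetracoordinate boronate 11; on warming, the C4–B bond migrates to C5 antiperiplanar to the departing benzoate, so C5 is inverted and the (R)-carbenoid becomes the (S)-configured C5 of 12. The closest known reaction type is the reagent-controlled lithiation–borylation homologation of the primary boron of a 1,2-bis(boronic ester) to a 1,3-bis(boronic ester), a stereospecific 1,2-metallate rearrangement. No ring is closed; one C–C bond (C4–C5) and one stereocentre (C5) are formed. C5 is controlled by the configuration of 10 alone, that is by the sparteine enantiomer, while C3 is untouched because the migrating carbon is C4 and not C3. The step needs site selectivity for the primary over the secondary boronic ester; this rests on the lower hindrance of the CH2–B centre, which the bulky diamine-bound carbenoid feels strongly, and on complexation at −78 °C. Complexation and migration are separated in temperature, so 12 appears only after surplus carbenoid has decomposed and cannot be homologated again. Because C3 stems from the catalyst of step 6 and C5 from the reagent, a wrong-handed event at either centre ends in the meso diastereomer, which can be separated at the diol stage.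

Step 8
Reactants: 12 (3S,5S)-1,7-bis[3-methoxy-4-(triisopropylsilyloxy)phenyl]-3,5-bis(pinacolboryl)heptane
Product: 13 (3S,5S)-1,7-bis[3-methoxy-4-(triisopropylsilyloxy)phenyl]heptane-3,5-diol
Conditions: NaBO3·4H2O, THF/H2O, rt
Reagents that add atoms: sodium perborate tetrahydrate (NaBO3·4H2O), [Na+].[O-]OB=O
Why: Oxidation of both secondary boronic esters; the alkyl group migrates from boron to oxygen with retention, so the (3S,5S) arrangement of 12 is carried into the anti diol. The mild oxidant leaves the aryl silyl ethers in place.

Step 9
Reactants: 13 (3S,5S)-1,7-bis[3-methoxy-4-(triisopropylsilyloxy)phenyl]heptane-3,5-diol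
Product: 15 (3S,5S)-5-hydroxy-1,7-bis[3-methoxy-4-(triisopropylsilyloxy)phenyl]heptan-3-yl acetate, via cyclic orthoester 14 (not isolated)
Conditions: MeC(OMe)3, PPTS (cat.), CH2Cl2, rt; then AcOH/H2O, rt
Reagents that add atoms: trimethyl orthoacetate, CC(OC)(OC)OC; water, O
Why: Acid-catalysed orthoester exchange gives the 2-methoxy-2-methyl-1,3-dioxane 14, whose hydrolysis passes through a dioxacarbenium ion that can deliver only one acetyl group per diol. The twofold symmetry of 13 makes both ring-opening modes give the same monoacetate.

Step 10
Reactants: 15 (3S,5S)-5-hydroxy-1,7-bis[3-methoxy-4-(triisopropylsilyloxy)phenyl]heptan-3-yl acetate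
Product: 16 (3S,5S)-5-hydroxy-1,7-bis(4-hydroxy-3-methoxyphenyl)heptan-3-yl acetate (CNP0293159.1)
Conditions: TBAF, AcOH, THF, 0 °C
Reagents that add atoms: none
Why: Fluoride-induced cleavage of aryl silyl ethers, fast at 0 °C because phenoxide is a good leaving group from silicon. The acetic acid buffer keeps the medium from becoming basic enough to cleave or transfer the acetate, and migration between O3 and O5 would be degenerate.

## Compound list

1 | eugenol (4-allyl-2-methoxyphenol) | C=CCc1ccc(O)c(OC)c1 | starting material
2 | (4-allyl-2-methoxyphenoxy)triisopropylsilane | C=CCc1ccc(O[Si](C(C)C)(C(C)C)C(C)C)c(OC)c1 | intermediate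
3 | 9-{3-[3-methoxy-4-(triisopropylsilyloxy)phenyl]propyl}-9-borabicyclo[3.3.1]nonane | COc1cc(CCCB2C3CCCC2CCC3)ccc1O[Si](C(C)C)(C(C)C)C(C)C | intermediate (not isolated)
4 | 3-[3-methoxy-4-(triisopropylsilyloxy)phenyl]propan-1-ol | OCCCc1ccc(O[Si](C(C)C)(C(C)C)C(C)C)c(OC)c1 | intermediate
5 | 3-[3-methoxy-4-(triisopropylsilyloxy)phenyl]propyl 2,4,6-triisopropylbenzoate | CC(C)c1cc(C(C)C)c(C(=O)OCCCc2ccc(O[Si](C(C)C)(C(C)C)C(C)C)c(OC)c2)c(C(C)C)c1 | intermediate
6 | 3-[3-methoxy-4-(triisopropylsilyloxy)phenyl]propanal | O=CCCc1ccc(O[Si](C(C)C)(C(C)C)C(C)C)c(OC)c1 | intermediate
7 | 4-[3-methoxy-4-(triisopropylsilyloxy)phenyl]but-1-ene | C=CCCc1ccc(O[Si](C(C)C)(C(C)C)C(C)C)c(OC)c1 | intermediate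
8 | bis(pinacolato)diboron | CC1(C)OB(OC1(C)C)B1OC(C)(C)C(C)(C)O1 | starting material
9 | (R)-4-[3-methoxy-4-(triisopropylsilyloxy)phenyl]-1,2-bis(pinacolboryl)butane | COc1cc(CC[C@H](B2OC(C)(C)C(C)(C)O2)CB2OC(C)(C)C(C)(C)O2)ccc1O[Si](C(C)C)(C(C)C)C(C)C | intermediate
10 | (R)-1-lithio-3-[3-methoxy-4-(triisopropylsilyloxy)phenyl]propyl 2,4,6-triisopropylbenzoate (formed as its (+)-sparteine complex) | CC(C)c1cc(C(C)C)c(C(=O)O[C@@H](CCc2ccc(O[Si](C(C)C)(C(C)C)C(C)C)c(OC)c2)[Li])c(C(C)C)c1 | intermediate (not isolated)
11 | lithium boronate complex of the primary boron of 9 with 10 (secondary C–B centre as in 9, R at the benzoate-bearing carbon) | [Li+].COc1cc(CC[C@H](B2OC(C)(C)C(C)(C)O2)C[B-]2(OC(C)(C)C(C)(C)O2)[C@H](CCc2ccc(O[Si](C(C)C)(C(C)C)C(C)C)c(OC)c2)OC(=O)c2c(C(C)C)cc(C(C)C)cc2C(C)C)ccc1O[Si](C(C)C)(C(C)C)C(C)C | intermediate (not isolated)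
12 | (3S,5S)-1,7-bis[3-methoxy-4-(triisopropylsilyloxy)phenyl]-3,5-bis(pinacolboryl)heptane | COc1cc(CC[C@H](B2OC(C)(C)C(C)(C)O2)C[C@H](CCc2ccc(O[Si](C(C)C)(C(C)C)C(C)C)c(OC)c2)B2OC(C)(C)C(C)(C)O2)ccc1O[Si](C(C)C)(C(C)C)C(C)C | intermediate
13 | (3S,5S)-1,7-bis[3-methoxy-4-(triisopropylsilyloxy)phenyl]heptane-3,5-diol | COc1cc(CC[C@H](O)C[C@H](CCc2ccc(O[Si](C(C)C)(C(C)C)C(C)C)c(OC)c2)O)ccc1O[Si](C(C)C)(C(C)C)C(C)C | intermediate
14 | (4S,6S)-2-methoxy-2-methyl-4,6-bis{2-[3-methoxy-4-(triisopropylsilyloxy)phenyl]ethyl}-1,3-dioxane | COc1cc(CC[C@H]2C[C@H](CCc3ccc(O[Si](C(C)C)(C(C)C)C(C)C)c(OC)c3)OC(C)(OC)O2)ccc1O[Si](C(C)C)(C(C)C)C(C)C | intermediate (not isolated)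
15 | (3S,5S)-5-hydroxy-1,7-bis[3-methoxy-4-(triisopropylsilyloxy)phenyl]heptan-3-yl acetate | COc1cc(CC[C@H](O)C[C@H](CCc2ccc(O[Si](C(C)C)(C(C)C)C(C)C)c(OC)c2)OC(C)=O)ccc1O[Si](C(C)C)(C(C)C)C(C)C | intermediate
16 | (3S,5S)-5-hydroxy-1,7-bis(4-hydroxy-3-methoxyphenyl)heptan-3-yl acetate (CNP0293159.1) | COc1cc(CC[C@H](O)C[C@H](CCc2ccc(O)c(OC)c2)OC(C)=O)ccc1O | target

## Step count and risks

Total number of steps: 10. Longest linear sequence: 9 steps (1, 2, 4, 5, 6, 7, 8, 9, 10); step 3 is a one-step branch from 4 that rejoins at step 7.

**Step 7 (key step).** The most likely failure is incomplete formation of the boronate complex. The primary boron of 9 carries a branch at its β-carbon, and the sparteine-bound carbenoid may reach it too slowly at −78 °C, so that the carbenoid decomposes on warming and 9 is returned. The second risk is erosion of stereochemical purity at C5: the selectivity of the deprotonation is fixed in the flask and cannot be checked or raised, and every wrong-handed insertion ends in the meso series.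

Fallback, from 5 back to 12: 5 is lithiated under the conditions of step 7 and 10 is trapped with Me3SnCl to give (R)-3-[3-methoxy-4-(triisopropylsilyloxy)phenyl]-1-(trimethylstannyl)propyl 2,4,6-triisopropylbenzoate F1. F1 can be stored and its enantiomeric purity measured before use. Tin–lithium exchange on F1 with n-BuLi in Et2O at −78 °C goes with retention and regenerates 10 free of diamine. This smaller carbenoid is added to 9 in no more than one equivalent; complex 11 rearranges on warming and the route is rejoined at 12.

**Step 6.** The most likely failure is insufficient facial selectivity in the alkene insertion, since the only substituent on the alkene is an unbranched alkyl chain. Each wrong-handed insertion is carried into the meso series in step 7 and costs material. A lesser risk is incomplete conversion through catalyst deactivation.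

Fallback, from 5 back to 9: 5 is lithiated with s-BuLi and (+)-sparteine as in step 7, and 10 is added at −78 °C to an excess of commercial bis(pinacolboryl)methane. The lithium boronate complex of bis(pinacolboryl)methane with 10 F2 rearranges on warming with migration of the CH2Bpin group and inversion at the carbenoid carbon, which gives 9. C3 then comes from reagent control instead of catalyst control, and the excess of the diboron reagent keeps the insertion at one.

**Step 9.** The most likely failure is incomplete closure of the six-membered orthoester, because the anti diol must place one side chain axial or adopt a twist conformation. Open-chain orthoesters would then give recovered diol and double acetylation on hydrolysis.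

Fallback, from 13 back to 15: 13 is heated with Bu2SnO in toluene with removal of water to give the dibutylstannylene acetal (4S,6S)-2,2-dibutyl-4,6-bis{2-[3-methoxy-4-(triisopropylsilyloxy)phenyl]ethyl}-1,3,2-dioxastannane F3, which is acylated once with acetyl chloride at 0 °C. The tin-bound second oxygen is freed on work-up and the route is rejoined at 15.

**Step 10.** The most likely failure is base-induced transfer or loss of the acetyl group while phenoxide is present during the fluoride treatment. Migration between O3 and O5 is harmless, but transfer between molecules would disproportionate the monoacetate.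

Fallback, from 13 back to 16: the order of the last two operations is reversed. 13 is desilylated first (TBAF, THF) to (3S,5S)-1,7-bis(4-hydroxy-3-methoxyphenyl)heptane-3,5-diol F4. F4 is then converted under the acidic conditions of step 9 into its cyclic orthoester (4S,6S)-4,6-bis[2-(4-hydroxy-3-methoxyphenyl)ethyl]-2-methoxy-2-methyl-1,3-dioxane F5; aryl orthoester linkages formed on the way revert to free phenol. Hydrolysis of F5 gives 16 directly, so the acetate never meets fluoride.

## Further compounds

F1 | step 7 | (R)-3-[3-methoxy-4-(triisopropylsilyloxy)phenyl]-1-(trimethylstannyl)propyl 2,4,6-triisopropylbenzoate | CC(C)c1cc(C(C)C)c(C(=O)O[C@@H](CCc2ccc(O[Si](C(C)C)(C(C)C)C(C)C)c(OC)c2)[Sn](C)(C)C)c(C(C)C)c1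
F2 | step 6 | lithium boronate complex of bis(pinacolboryl)methane with 10 (R at the benzoate-bearing carbon) | [Li+].CC(C)c1cc(C(C)C)c(C(=O)O[C@@H](CCc2ccc(O[Si](C(C)C)(C(C)C)C(C)C)c(OC)c2)[B-]2(CB3OC(C)(C)C(C)(C)O3)OC(C)(C)C(C)(C)O2)c(C(C)C)c1
F3 | step 9 | (4S,6S)-2,2-dibutyl-4,6-bis{2-[3-methoxy-4-(triisopropylsilyloxy)phenyl]ethyl}-1,3,2-dioxastannane | COc1cc(CC[C@H]2C[C@H](CCc3ccc(O[Si](C(C)C)(C(C)C)C(C)C)c(OC)c3)O[Sn](CCCC)(CCCC)O2)ccc1O[Si](C(C)C)(C(C)C)C(C)C
F4 | step 10 | (3S,5S)-1,7-bis(4-hydroxy-3-methoxyphenyl)heptane-3,5-diol | COc1cc(CC[C@H](O)C[C@H](CCc2ccc(O)c(OC)c2)O)ccc1O
F5 | step 10 | (4S,6S)-4,6-bis[2-(4-hydroxy-3-methoxyphenyl)ethyl]-2-methoxy-2-methyl-1,3-dioxane | COc1cc(CC[C@H]2C[C@H](CCc3ccc(O)c(OC)c3)OC(C)(OC)O2)ccc1O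
A1 | alternative 1 | propane-1,3-diol | OCCCO
A2 | alternative 1 | allyl acetate | C=CCOC(C)=O
A3 | alternative 1 | (4S,6S)-nona-1,8-diene-4,6-diol | C=CC[C@H](O)C[C@H](CC=C)O
A4 | alternative 2 | (3S,4E)-1,7-bis[4-(benzyloxy)-3-methoxyphenyl]hept-4-en-3-ol (the 5S, 3E allylic alcohol in target numbering) | COc1cc(CC/C=C/[C@H](CCc2ccc(OCc3ccccc3)c(OC)c2)O)ccc1OCc1ccccc1
A5 | alternative 2 | erythro trans-3,4-epoxy-1,7-bis[4-(benzyloxy)-3-methoxyphenyl]heptan-5-ol (target numbering) | COc1cc(CC[C@@H]4O[C@H]4[C@H](CCc2ccc(OCc3ccccc3)c(OC)c2)O)ccc1OCc1ccccc1
A6 | alternative 3 | (3S,5E,7R)-7-acetoxy-1-[4-(benzyloxy)-3-methoxyphenyl]-7-[4-(tert-butoxycarbonyloxy)-3-methoxyphenyl]-3-(tert-butyldimethylsilyloxy)hept-5-ene | COc1cc(CC[C@H](O[Si](C)(C)C(C)(C)C)C/C=C/[C@@H](OC(C)=O)c2ccc(OC(=O)OC(C)(C)C)c(OC)c2)ccc1OCc1ccccc1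
A7 | alternative 3 | (3S,5R,6E)-5-acetoxy-1-[4-(benzyloxy)-3-methoxyphenyl]-7-[4-(tert-butoxycarbonyloxy)-3-methoxyphenyl]-3-(tert-butyldimethylsilyloxy)hept-6-ene | COc1cc(CC[C@H](O[Si](C)(C)C(C)(C)C)C[C@H](/C=C/c2ccc(OC(=O)OC(C)(C)C)c(OC)c2)OC(C)=O)ccc1OCc1ccccc1
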